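**Retrosynthetic overview**
1. Both rings are cut in one operation. The O6–C12 lactone bond goes first, then C6–C7 of the ten-membered ring (the farnesyl C1–C10 bond), which leads back to an acyclic, fully oxidised farnesane.
2. In this seco compound, C6 is an aldehyde masked together with O15 as one cyclic methyl acetal. C7=C11(CO2Me)–C13H2Bpin is the π-nucleophile, and boron leaves C13 where the germacrenyl cation loses H+, so C11=C13 appears as in germacrene A acid.
3. The allylboronate (C8 cis to CO2Me) comes from an (E)-α-bromoacrylate by Negishi coupling. The bromoacrylate comes from the C7 α-acyloxy aldehyde by a bromo-HWE reaction, and the aldehyde from a vinyl group by oxidative cleavage.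
4. C1=C10 (E by CIP, cis within the ring) is an HWE junction. The C1 aldehyde carries C4, set by Cu-catalysed conjugate addition to furanone. The phosphonoacetate carries C8–O-isobutyrate, set by Rh-catalysed addition of isobutyric acid to an alkyne.
5. Forward ring order: carbocycle (C6–C7) first, then γ-lactone (O6–C12), in the same flask in the last step.

Positions are given in germacrane numbering (C1–C15).
Assumption: in the two catalytic asymmetric steps (1 and 5), the ligand enantiomer is chosen to give the drawn configuration.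

**Step 1**
Reactants: 1 furan-2(5H)-one; 2 but-3-en-1-ylmagnesium bromide
Product: 4 (4S)-4-(but-3-en-1-yl)oxolan-2-one, via bis(but-3-en-1-yl)zinc 3 (not isolated)
Conditions: 2 (3 equiv), ZnCl2 (1.5 equiv), Et2O, 0 °C to rt, 1,4-dioxane (Mg salts filtered off); (CuOTf)2·C6H6 (2 mol %), valine-based phosphine–Schiff-base peptide ligand (5 mol %), toluene, −30 °C, slow addition of 1; 1 M HCl
Reagents that add atoms: none
Why: This is a Cu-catalysed asymmetric conjugate addition of a dialkylzinc to an unsaturated lactone, in which the chiral Cu–phosphine complex delivers the butenyl group to one face of the butenolide and so sets C4 (S), while the terminal alkene is inert.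

**Step 2**
Reactants: 4 (4S)-4-(but-3-en-1-yl)oxolan-2-one
Product: 6 (4S)-4-(but-3-en-1-yl)-2-methoxyoxolane (anomer mixture), via lactol 5 (not isolated)
Conditions: DIBAL-H (1.1 equiv), CH2Cl2, −78 °C; Rochelle salt; crude 5, MeOH, PPTS (5 mol %), rt
Reagents that add atoms: methanol, CO
Why: DIBAL-H reduction of the lactone stops at the aluminium lactolate at −78 °C, and acid-catalysed acetalisation then masks O15 and the C6 aldehyde together in one cyclic acetal without touching C4.

**Step 3**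
Reactants: 6 (4S)-4-(but-3-en-1-yl)-2-methoxyoxolane
Product: 8 3-[(3S)-5-methoxyoxolan-3-yl]propanal, via secondary ozonide 7 (not isolated)
Conditions: O3, CH2Cl2, −78 °C (Sudan III end point); Me2S, −78 °C to rt
Reagents that add atoms: ozone, [O-][O+]=O
Why: Ozonolysis with reductive work-up cleaves the only alkene to the C1 aldehyde much faster than ozone attacks the acetal C–H at −78 °C.

**Step 4**
Reactants: 9 methyl 2-(diethoxyphosphoryl)acetate; 10 4-bromobut-1-yne
Product: 11 methyl 2-(diethoxyphosphoryl)hex-5-ynoate (racemic)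
Conditions: NaH, DMF, 0 °C; 10, NaI (10 mol %), 50 °C
Reagents that add atoms: none
Why: This is an SN2 C-alkylation of the soft, stabilised phosphonoacetate carbanion, which is too weak a base to deprotonate the alkyne or to eliminate HBr to any large extent.

**Step 5**
Reactants: 11 methyl 2-(diethoxyphosphoryl)hex-5-ynoate; 12 2-methylpropanoic acid
Product: 13 methyl (4R)-2-(diethoxyphosphoryl)-4-[(2-methylpropanoyl)oxy]hex-5-enoate (1:1 at C2)
Conditions: [Rh(cod)Cl]2 (2.5 mol %), Cp-DIOP (7.5 mol %), 12 (1.5 equiv), DCE, 70 °C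
Reagents that add atoms: none
Why: This is a Rh-catalysed redox-neutral hydro-acyloxylation (alkyne-to-allene isomerisation, Rh–H addition to a π-allyl, carboxylate attack at the branched terminus), in which the chiral diphosphine sets C8 (R) and installs the final isobutyrate directly, so O8 is never free to lactonise onto C14.

**Step 6**
Reactants: 8 3-[(3S)-5-methoxyoxolan-3-yl]propanal; 13 methyl (4R)-2-(diethoxyphosphoryl)-4-[(2-methylpropanoyl)oxy]hex-5-enoate
Product: 14 methyl (2E)-5-[(3S)-5-methoxyoxolan-3-yl]-2-{(2R)-2-[(2-methylpropanoyl)oxy]but-3-en-1-yl}pent-2-enoate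
Conditions: LiCl, DBU, MeCN, 0 °C to rt; E/Z isomers separated
Reagents that add atoms: none
Why: The Horner–Wadsworth–Emmons reaction under mild Masamune–Roush conditions equilibrates to the (E)-enoate (C2 trans to CO2Me, which is the ring-cis 1(10) geometry), removes the stereocentre at C10 and leaves the isobutyrate and acetal intact.

**Step 7**
Reactants: 14 methyl (2E)-5-[(3S)-5-methoxyoxolan-3-yl]-2-{(2R)-2-[(2-methylpropanoyl)oxy]but-3-en-1-yl}pent-2-enoate
Product: 16 methyl (2E)-5-[(3S)-5-methoxyoxolan-3-yl]-2-{(2R)-2-[(2-methylpropanoyl)oxy]-3-oxopropyl}pent-2-enoate, via vicinal diol 15 (not isolated)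
Conditions: OsO4 (2 mol %), NaIO4 (4 equiv), 2,6-lutidine (2 equiv), dioxane/H2O 3:1, rt
Reagents that add atoms: sodium periodate, [Na+].[O-]I(=O)(=O)=O
Why: In this Lemieux–Johnson cleavage the monosubstituted vinyl group is osmylated far faster than the trisubstituted, ester-deactivated C1=C10 alkene, and the lutidine buffer protects the acetal and the C8 configuration.

**Step 8**
Reactants: 17 methyl 2-[bis(2,2,2-trifluoroethoxy)phosphoryl]acetate
Product: 18 methyl 2-[bis(2,2,2-trifluoroethoxy)phosphoryl]-2-bromoacetate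
Conditions: NaH (1.0 equiv), THF, 0 °C; added to Br2 (1.0 equiv), −78 to 0 °C
Reagents that add atoms: bromine, BrBr
Why: This is an electrophilic α-bromination of the phosphonate carbanion, and traces of unbrominated and dibrominated phosphonate comproportionate under the base used in step 9.

**Step 9**
Reactants: 16 methyl (2E)-5-[(3S)-5-methoxyoxolan-3-yl]-2-{(2R)-2-[(2-methylpropanoyl)oxy]-3-oxopropyl}pent-2-enoate; 18 methyl 2-[bis(2,2,2-trifluoroethoxy)phosphoryl]-2-bromoacetate
Product: 19 dimethyl (2E,4R,6E)-2-bromo-6-{3-[(3S)-5-methoxyoxolan-3-yl]propylidene}-4-[(2-methylpropanoyl)oxy]hept-2-enedioate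
Conditions: 18, t-BuOK, 18-crown-6, THF, −78 °C; then 16, −78 °C
Reagents that add atoms: none
Why: In this Still–Gennari-type HWE reaction the electron-poor trifluoroethyl phosphonate eliminates under kinetic control, placing C8 cis to CO2Me [(E)-α-bromoacrylate], and the weakly basic preformed anion does not epimerise C8 at −78 °C.

**Step 10**
Reactants: 19 dimethyl (2E,4R,6E)-2-bromo-6-{3-[(3S)-5-methoxyoxolan-3-yl]propylidene}-4-[(2-methylpropanoyl)oxy]hept-2-enedioate; 20 2-(iodomethyl)-4,4,5,5-tetramethyl-1,3,2-dioxaborolane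
Product: 22 dimethyl (2Z,4R,6E)-6-{3-[(3S)-5-methoxyoxolan-3-yl]propylidene}-4-[(2-methylpropanoyl)oxy]-2-[(4,4,5,5-tetramethyl-1,3,2-dioxaborolan-2-yl)methyl]hept-2-enedioate, via borylmethylzinc iodide 21 (not isolated)
Conditions: 20, Zn dust, THF, rt; then 19, Pd(PPh3)4 (5 mol %), THF, rt
Reagents that add atoms: none
Why: The Negishi coupling of the borylmethylzinc reagent with an activated alkenyl bromide proceeds with retention of geometry, giving the allylboronate with C8 trans to C13H2B (E-crotyl type), and oxidative addition into C–Br is faster than ionisation of the allylic isobutyrate.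

**Step 11**
Reactants: 22 dimethyl (2Z,4R,6E)-6-{3-[(3S)-5-methoxyoxolan-3-yl]propylidene}-4-[(2-methylpropanoyl)oxy]-2-[(4,4,5,5-tetramethyl-1,3,2-dioxaborolan-2-yl)methyl]hept-2-enedioate
Product: 26 CNP0251148.1 = methyl (3aS,4R,6E,10S,11aR)-10-(hydroxymethyl)-3-methylidene-4-[(2-methylpropanoyl)oxy]-2-oxo-2,3,3a,4,5,8,9,10,11,11a-decahydrocyclodeca[b]furan-6-carboxylate, via lactol 23 (not isolated), via hydroxy aldehyde 24 (not isolated), via macrocyclic borate 25 (not isolated)
Conditions: Sc(OTf)3 (20 mol %), MeCN/H2O 50:1, 50 °C, 22 added by syringe pump over 12 h (final 1 mM); then p-TsOH·H2O (20 mol %), rt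
Reagents that add atoms: water, O
Why: Proposed new method: Sc(III)/H2O hydrolyses the cyclic acetal to lactol 23, whose open tautomer 24 presents the C6 aldehyde to the internal 2-(methoxycarbonyl)allylboronate; a closed Zimmerman–Traxler chair (C5 and C8 both equatorial because C8 is trans to C13H2B) then forms C6–C7 with SE2′ shift of the alkene to C11=C13, giving the 6,7-anti borate 25; A(1,3) strain between H8 and the cis CO2Me fixes the C8 rotamer (H inside, C9 anti, O-acyl outside), so C6 adds to the C7 face that gives 6R,7S next to 8R, and O6 then closes the trans γ-lactone on C12; the closest known reaction types are the Lewis-acid-catalysed intermolecular tandem allylboration–lactonisation of 2-alkoxycarbonyl allylboronates, the allylation of lactols through their hydroxy-aldehyde tautomers, and Barbier/Nozaki–Hiyama closures of ten-membered germacranolides.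

**Compound list**
1 | furan-2(5H)-one | O=C1C=CCO1 | starting material
2 | but-3-en-1-ylmagnesium bromide (THF solution) | C=CCC[Mg]Br | starting material
3 | bis(but-3-en-1-yl)zinc | C=CCC[Zn]CCC=C | intermediate
4 | (4S)-4-(but-3-en-1-yl)oxolan-2-one | O=C1C[C@@H](CO1)CCC=C | intermediate
5 | (4S)-4-(but-3-en-1-yl)oxolan-2-ol (anomers) | OC1C[C@@H](CO1)CCC=C | intermediate
6 | (4S)-4-(but-3-en-1-yl)-2-methoxyoxolane (anomers) | COC1C[C@@H](CO1)CCC=C | intermediate
7 | 3-{2-[(3S)-5-methoxyoxolan-3-yl]ethyl}-1,2,4-trioxolane | COC1C[C@@H](CO1)CCC2OCOO2 | intermediate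
8 | 3-[(3S)-5-methoxyoxolan-3-yl]propanal | COC1C[C@@H](CO1)CCC=O | intermediate
9 | methyl 2-(diethoxyphosphoryl)acetate | CCOP(=O)(CC(=O)OC)OCC | starting material
10 | 4-bromobut-1-yne | C#CCCBr | starting material
11 | methyl 2-(diethoxyphosphoryl)hex-5-ynoate | C#CCCC(C(=O)OC)P(=O)(OCC)OCC | intermediate
12 | 2-methylpropanoic (isobutyric) acid | CC(C)C(=O)O | starting material
13 | methyl (4R)-2-(diethoxyphosphoryl)-4-[(2-methylpropanoyl)oxy]hex-5-enoate | C=C[C@H](OC(=O)C(C)C)CC(C(=O)OC)P(=O)(OCC)OCC | intermediate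
14 | methyl (2E)-5-[(3S)-5-methoxyoxolan-3-yl]-2-{(2R)-2-[(2-methylpropanoyl)oxy]but-3-en-1-yl}pent-2-enoate | COC1C[C@@H](CO1)CC/C=C(/C(=O)OC)C[C@@H](OC(=O)C(C)C)C=C | intermediate
15 | methyl (2E)-2-{(2R)-3,4-dihydroxy-2-[(2-methylpropanoyl)oxy]butyl}-5-[(3S)-5-methoxyoxolan-3-yl]pent-2-enoate | COC1C[C@@H](CO1)CC/C=C(/C(=O)OC)C[C@@H](OC(=O)C(C)C)C(O)CO | intermediate
16 | methyl (2E)-5-[(3S)-5-methoxyoxolan-3-yl]-2-{(2R)-2-[(2-methylpropanoyl)oxy]-3-oxopropyl}pent-2-enoate | COC1C[C@@H](CO1)CC/C=C(/C(=O)OC)C[C@@H](OC(=O)C(C)C)C=O | intermediate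
17 | methyl 2-[bis(2,2,2-trifluoroethoxy)phosphoryl]acetate | COC(=O)CP(=O)(OCC(F)(F)F)OCC(F)(F)F | starting material
18 | methyl 2-[bis(2,2,2-trifluoroethoxy)phosphoryl]-2-bromoacetate | COC(=O)C(Br)P(=O)(OCC(F)(F)F)OCC(F)(F)F | intermediate
19 | dimethyl (2E,4R,6E)-2-bromo-6-{3-[(3S)-5-methoxyoxolan-3-yl]propylidene}-4-[(2-methylpropanoyl)oxy]hept-2-enedioate | COC1C[C@@H](CO1)CC/C=C(/C(=O)OC)C[C@@H](OC(=O)C(C)C)/C=C(/Br)C(=O)OC | intermediate
20 | 2-(iodomethyl)-4,4,5,5-tetramethyl-1,3,2-dioxaborolane | ICB1OC(C)(C)C(C)(C)O1 | starting material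
21 | iodo[(4,4,5,5-tetramethyl-1,3,2-dioxaborolan-2-yl)methyl]zinc | I[Zn]CB1OC(C)(C)C(C)(C)O1 | intermediate
22 | dimethyl (2Z,4R,6E)-6-{3-[(3S)-5-methoxyoxolan-3-yl]propylidene}-4-[(2-methylpropanoyl)oxy]-2-[(pinacolboryl)methyl]hept-2-enedioate | COC1C[C@@H](CO1)CC/C=C(/C(=O)OC)C[C@@H](OC(=O)C(C)C)/C=C(/CB2OC(C)(C)C(C)(C)O2)C(=O)OC | intermediate
23 | lactol of 22 (5-hydroxyoxolan-3-yl in place of 5-methoxyoxolan-3-yl) | OC1C[C@@H](CO1)CC/C=C(/C(=O)OC)C[C@@H](OC(=O)C(C)C)/C=C(/CB2OC(C)(C)C(C)(C)O2)C(=O)OC | intermediate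
24 | open tautomer of 23: C6 aldehyde, free C15–OH (4S,8R) | O=CC[C@@H](CO)CC/C=C(/C(=O)OC)C[C@@H](OC(=O)C(C)C)/C=C(/CB1OC(C)(C)C(C)(C)O1)C(=O)OC | intermediate
25 | methyl (1E,5S,7R,8S,9R)-5-(hydroxymethyl)-8-(3-methoxy-3-oxoprop-1-en-2-yl)-9-[(2-methylpropanoyl)oxy]-7-[(pinacolboryl)oxy]cyclodec-1-ene-1-carboxylate | C=C(C(=O)OC)[C@H]1[C@H](OB2OC(C)(C)C(C)(C)O2)C[C@@H](CO)CC/C=C(/C(=O)OC)C[C@H]1OC(=O)C(C)C | intermediate
26 | CNP0251148.1 (germacrane numbering 4S,6R,7S,8R; 1(10)E) | C=C1C(=O)O[C@@H]2C[C@@H](CO)CC/C=C(/C(=O)OC)C[C@@H](OC(=O)C(C)C)[C@@H]12 | target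

**Step count**
Total step count: 11.
Longest linear sequence: 8 (steps 1, 2, 3, 6, 7, 9, 10, 11).

**Three steps most likely to fail**

*Step 11.* The risks are oligomerisation at the medium-ring closure, attack on the wrong C7 face, and capture of the cyclic oxocarbenium ion instead of the aldehyde. The fallback sets out from 16 and comes back at 26. It keeps the C6–C7 closure but replaces the stereospecific allylboron with a stereoconvergent allylchromium.
- A DABCO-promoted Morita–Baylis–Hillman reaction of 16 with methyl acrylate gives dimethyl (4R,6E)-3-hydroxy-6-{3-[(3S)-5-methoxyoxolan-3-yl]propylidene}-2-methylidene-4-[(2-methylpropanoyl)oxy]heptanedioate F1. The C7 epimers are irrelevant.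
- PBr3 (SN2′) converts F1 into dimethyl (2Z,4R,6E)-2-(bromomethyl)-6-{3-[(3S)-5-methoxyoxolan-3-yl]propylidene}-4-[(2-methylpropanoyl)oxy]hept-2-enedioate F2.
- Aqueous acetic acid frees dimethyl (2Z,4R,6E)-2-(bromomethyl)-6-{3-[(3S)-5-hydroxyoxolan-3-yl]propylidene}-4-[(2-methylpropanoyl)oxy]hept-2-enedioate F3.
- Slow addition of F3 to CrCl2 in THF/DMF (Nozaki–Hiyama allylation) closes the ring through a configurationally mobile allylchromium(III), which is anti-selective whatever the bromide geometry.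
- This gives methyl (1E,5S,7R,8S,9R)-7-hydroxy-5-(hydroxymethyl)-8-(3-methoxy-3-oxoprop-1-en-2-yl)-9-[(2-methylpropanoyl)oxy]cyclodec-1-ene-1-carboxylate F4, which lactonises to 26 on acidic work-up.

*Step 5.* The risks are the tolerance of the acidic phosphonoacetate, the ee obtainable with an aliphatic acid, and diene formation. The fallback sets out from 9 and comes back at 13. It replaces the Rh-hydride alkyne chemistry with a Pd(II)-catalysed asymmetric SN2′ esterification.
- The sodium salt of 9 is alkylated with (Z)-4-chlorobut-2-en-1-ol to give methyl (4Z)-2-(diethoxyphosphoryl)-6-hydroxyhex-4-enoate F5.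
- Cl3CCN with catalytic DBU gives methyl (4Z)-2-(diethoxyphosphoryl)-6-[(2,2,2-trichloroethanimidoyl)oxy]hex-4-enoate F6.
- A chiral cobalt-sandwich oxazoline palladacycle acetate (COP-OAc type) with isobutyric acid 12 in CH2Cl2 delivers the branched (R)-ester 13.

*Step 1.* The risks are Michael oligomerisation of the zinc enolate with 1 and a modest ee on the five-membered lactone. The fallback sets out from 2 and comes back at 4. It moves the conjugate addition to an acyclic enoate and closes the lactone afterwards.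
- 2 is added to methyl (E)-4-[(tert-butyldimethylsilyl)oxy]but-2-enoate with CuBr·SMe2 and a ferrocenyl diphosphine in t-BuOMe at −75 °C. This gives methyl (3S)-3-({[tert-butyl(dimethyl)silyl]oxy}methyl)hept-6-enoate F7.
- Treating F7 with 1 M HCl in THF removes the silyl group and lactonises it to 4.

**Further compounds**
F1 | step 11 | dimethyl (4R,6E)-3-hydroxy-6-{3-[(3S)-5-methoxyoxolan-3-yl]propylidene}-2-methylidene-4-[(2-methylpropanoyl)oxy]heptanedioate | COC1C[C@@H](CO1)CC/C=C(/C(=O)OC)C[C@@H](OC(=O)C(C)C)C(O)C(=C)C(=O)OC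
F2 | step 11 | dimethyl (2Z,4R,6E)-2-(bromomethyl)-6-{3-[(3S)-5-methoxyoxolan-3-yl]propylidene}-4-[(2-methylpropanoyl)oxy]hept-2-enedioate | COC1C[C@@H](CO1)CC/C=C(/C(=O)OC)C[C@@H](OC(=O)C(C)C)/C=C(\CBr)C(=O)OC
F3 | step 11 | dimethyl (2Z,4R,6E)-2-(bromomethyl)-6-{3-[(3S)-5-hydroxyoxolan-3-yl]propylidene}-4-[(2-methylpropanoyl)oxy]hept-2-enedioate | OC1C[C@@H](CO1)CC/C=C(/C(=O)OC)C[C@@H](OC(=O)C(C)C)/C=C(\CBr)C(=O)OC
F4 | step 11 | methyl (1E,5S,7R,8S,9R)-7-hydroxy-5-(hydroxymethyl)-8-(3-methoxy-3-oxoprop-1-en-2-yl)-9-[(2-methylpropanoyl)oxy]cyclodec-1-ene-1-carboxylate | C=C(C(=O)OC)[C@H]1[C@H](O)C[C@@H](CO)CC/C=C(/C(=O)OC)C[C@H]1OC(=O)C(C)C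
F5 | step 5 | methyl (4Z)-2-(diethoxyphosphoryl)-6-hydroxyhex-4-enoate | OC/C=C\CC(C(=O)OC)P(=O)(OCC)OCC
F6 | step 5 | methyl (4Z)-2-(diethoxyphosphoryl)-6-[(2,2,2-trichloroethanimidoyl)oxy]hex-4-enoate | N=C(OC/C=C\CC(C(=O)OC)P(=O)(OCC)OCC)C(Cl)(Cl)Cl
F7 | step 1 | methyl (3S)-3-({[tert-butyl(dimethyl)silyl]oxy}methyl)hept-6-enoate | COC(=O)C[C@@H](CO[Si](C)(C)C(C)(C)C)CCC=C
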